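**Retrosynthetic overview**
1. C11=C12: Wittig olefination of the C1–C11 allylic phosphonium salt with the commercial C10 dialdehyde 12 (last step, convergent).
2. 5,6-Epoxide (the only ring made in the route, closed in step 4): bromohydrin formation and closure on the C5=C6 alkene, with the face set by the bought C3 centre.
3. C8=O and C5=C6: a [3,3]-sigmatropic oxygen shift (Meyer–Schuster rearrangement through the propargyl vanadate) moves the carbinol oxygen from C6 to C8; base equilibration then puts the alkene into the ring.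
4. C6–C7: the acetylide of enynol 3 adds to the ketone of silylated (4R,6R)-actinol, which supplies the six-membered ring and C3.

Assumption: actinol 1, enynol 3 and C10 dialdehyde 12 are taken as purchasable; positions are given in carotenoid numbering (C1–C12′, ring C1–C6, chain C7 onwards).

**Step 1**
Reactants: 1 (4R,6R)-4-hydroxy-2,2,6-trimethylcyclohexan-1-one (actinol)
Product: 2 (4R,6R)-4-(tert-butyldimethylsilyloxy)-2,2,6-trimethylcyclohexan-1-one
Conditions: TBSCl, imidazole, DMF, rt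
Reagents that add atoms: tert-butyldimethylsilyl chloride (TBSCl), CC(C)(C)[Si](C)(C)Cl
Why: Silyl ether formation at the secondary alcohol; no stereocentre is touched, and the bulky group later fixes the ring conformation.

**Step 2**
Reactants: 2 (4R,6R)-4-(tert-butyldimethylsilyloxy)-2,2,6-trimethylcyclohexan-1-one; 3 (E)-3-methylpent-2-en-4-yn-1-ol
Product: 5 (4R,6R)-4-(tert-butyldimethylsilyloxy)-1-[(3E)-5-(tert-butyldimethylsilyloxy)-3-methylpent-3-en-1-yn-1-yl]-2,2,6-trimethylcyclohexan-1-ol (carbinol epimers), via dilithium dialkoxide 4 (not isolated)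
Conditions: 3 (1.3 equiv), n-BuLi (2.6 equiv), THF, −78 to −20 °C; then 2, −78 to 0 °C; then TBSCl (1.5 equiv), imidazole (0.2 equiv), 0 °C to rt; H2O work-up
Reagents that add atoms: tert-butyldimethylsilyl chloride (TBSCl), CC(C)(C)[Si](C)(C)Cl
Why: 1,2-Addition of the lithium acetylide (alkoxide/acetylide dianion) to the hindered ketone, then in-situ silylation of the primary alkoxide only (the neopentyl tertiary alkoxide is too hindered); the new carbinol centre and C5 need no control because both are erased in step 3.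

**Step 3**
Reactants: 5 (4R,6R)-4-(tert-butyldimethylsilyloxy)-1-[(3E)-5-(tert-butyldimethylsilyloxy)-3-methylpent-3-en-1-yn-1-yl]-2,2,6-trimethylcyclohexan-1-ol
Product: 7 (3E)-5-(tert-butyldimethylsilyloxy)-1-[(4R)-4-(tert-butyldimethylsilyloxy)-2,6,6-trimethylcyclohex-1-en-1-yl]-3-methylpent-3-en-2-one, via exocyclic dienone 6 (not isolated)
Conditions: VO(OSiPh3)3 (5 mol %), Ph3SiOH (20 mol %), xylene, 140 °C; then DBU (0.3 equiv), 80 °C, argon
Reagents that add atoms: none
Why: Oxo-vanadium-catalysed Meyer–Schuster rearrangement, in which the propargyl vanadate ester formed on the catalyst undergoes a [3,3]-sigmatropic shift that makes the C8–O bond at the expense of C6–O and the allenol tautomerises to dienone 6; DBU then equilibrates the strained exocyclic C6=C7 bond into the ring (tetrasubstituted C5=C6, chain enone stays conjugated and E), which erases C5 and C6 so that only the bought C3 centre remains.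

**Step 4**
Reactants: 7 (3E)-5-(tert-butyldimethylsilyloxy)-1-[(4R)-4-(tert-butyldimethylsilyloxy)-2,6,6-trimethylcyclohex-1-en-1-yl]-3-methylpent-3-en-2-one
Product: 9 (3E)-5-(tert-butyldimethylsilyloxy)-1-[(1S,4S,6R)-4-(tert-butyldimethylsilyloxy)-2,2,6-trimethyl-7-oxabicyclo[4.1.0]heptan-1-yl]-3-methylpent-3-en-2-one, via bromohydrin 8 (not isolated)
Conditions: NBS (1.05 equiv), THF–H2O (4:1), 0 °C; then K2CO3 (1.5 equiv), MeOH, 0 °C, 15 min
Reagents that add atoms: water, O
Why: Halohydrin route to the epoxide: with 3-OTBS equatorial the axial C1 methyl blocks the face anti to the silyloxy group, so Br+ adds syn to it, oxygen (water, relayed through the C8 carbonyl as a hemiketal) opens the bromonium ion trans-diaxially at C5 from the anti face (Fürst–Plattner), and alkoxide displacement of the tertiary bromide with inversion at C6 closes the epoxide anti to C3–O, i.e. (5R,6S), whereas a peracid would be expected to deliver oxygen mainly to the syn face.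

**Step 5**
Reactants: 9 (3E)-5-(tert-butyldimethylsilyloxy)-1-[(1S,4S,6R)-4-(tert-butyldimethylsilyloxy)-2,2,6-trimethyl-7-oxabicyclo[4.1.0]heptan-1-yl]-3-methylpent-3-en-2-one
Product: 10 (3E)-5-hydroxy-1-[(1S,4S,6R)-4-hydroxy-2,2,6-trimethyl-7-oxabicyclo[4.1.0]heptan-1-yl]-3-methylpent-3-en-2-one
Conditions: HF·pyridine, pyridine, THF, 0 °C to rt
Reagents that add atoms: none
Why: Fluoride-mediated cleavage of both silyl ethers under buffered, non-basic conditions that spare the base-labile β,γ-epoxy ketone; no stereocentre is touched.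

**Step 6**
Reactants: 10 (3E)-5-hydroxy-1-[(1S,4S,6R)-4-hydroxy-2,2,6-trimethyl-7-oxabicyclo[4.1.0]heptan-1-yl]-3-methylpent-3-en-2-one
Product: 11 (3E)-5-bromo-1-[(1S,4S,6R)-4-hydroxy-2,2,6-trimethyl-7-oxabicyclo[4.1.0]heptan-1-yl]-3-methylpent-3-en-2-one
Conditions: CBr4 (1.05 equiv), PPh3 (1.1 equiv), CH2Cl2, −30 to 0 °C
Reagents that add atoms: carbon tetrabromide, BrC(Br)(Br)Br
Why: Appel reaction under neutral conditions; the primary allylic alcohol reacts much faster than the secondary ring alcohol, and no stereocentre is involved.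

**Step 7**
Reactants: 11 (3E)-5-bromo-1-[(1S,4S,6R)-4-hydroxy-2,2,6-trimethyl-7-oxabicyclo[4.1.0]heptan-1-yl]-3-methylpent-3-en-2-one; 12 (2E,4E,6E)-2,7-dimethylocta-2,4,6-trienedial
Product: 15 (2E,4E,6E,8E,10E)-13-[(1S,4S,6R)-4-hydroxy-2,2,6-trimethyl-7-oxabicyclo[4.1.0]heptan-1-yl]-2,7,11-trimethyl-12-oxotrideca-2,4,6,8,10-pentaenal, via phosphonium bromide 13 (not isolated), via ylide 14 (not isolated)
Conditions: PPh3 (1.05 equiv), MeCN, rt; then 12 (3 equiv), 1,2-epoxybutane, EtOH, 50 °C; then I2 (cat.), CH2Cl2, daylight, rt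
Reagents that add atoms: none
Why: Wittig olefination: SN2 attack of PPh3 gives 13, its acidic γ-protons are removed under neutral epoxide-scavenger conditions (no enolisation of the β,γ-epoxy ketone), the vinylogous acyl ylide 14 condenses once with the excess dialdehyde, and iodine-catalysed equilibration converts the 11Z fraction into the all-E target with C3, C5 and C6 untouched.

**Compound list**
1 | (4R,6R)-4-hydroxy-2,2,6-trimethylcyclohexan-1-one | C[C@@H]1C[C@@H](O)CC(C)(C)C1=O | starting material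
2 | (4R,6R)-4-(tert-butyldimethylsilyloxy)-2,2,6-trimethylcyclohexan-1-one | C[C@@H]1C[C@@H](O[Si](C)(C)C(C)(C)C)CC(C)(C)C1=O | intermediate
3 | (E)-3-methylpent-2-en-4-yn-1-ol | C#C/C(C)=C/CO | starting material
4 | dilithium dialkoxide of the acetylide adduct (tertiary and primary alkoxide, carbinol epimers) | [Li+].[Li+].C[C@@H]1C[C@@H](O[Si](C)(C)C(C)(C)C)CC(C)(C)C1([O-])C#C/C(C)=C/C[O-] | intermediate
5 | (4R,6R)-4-(tert-butyldimethylsilyloxy)-1-[(3E)-5-(tert-butyldimethylsilyloxy)-3-methylpent-3-en-1-yn-1-yl]-2,2,6-trimethylcyclohexan-1-ol (carbinol epimers) | C[C@@H]1C[C@@H](O[Si](C)(C)C(C)(C)C)CC(C)(C)C1(O)C#C/C(C)=C/CO[Si](C)(C)C(C)(C)C | intermediate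
6 | (3E)-5-(tert-butyldimethylsilyloxy)-1-[(4R,6R)-4-(tert-butyldimethylsilyloxy)-2,2,6-trimethylcyclohexylidene]-3-methylpent-3-en-2-one (exocyclic geometry not defined) | C[C@@H]1C[C@@H](O[Si](C)(C)C(C)(C)C)CC(C)(C)C1=CC(=O)/C(C)=C/CO[Si](C)(C)C(C)(C)C | intermediate
7 | (3E)-5-(tert-butyldimethylsilyloxy)-1-[(4R)-4-(tert-butyldimethylsilyloxy)-2,6,6-trimethylcyclohex-1-en-1-yl]-3-methylpent-3-en-2-one | CC1=C(CC(=O)/C(C)=C/CO[Si](C)(C)C(C)(C)C)C(C)(C)C[C@H](O[Si](C)(C)C(C)(C)C)C1 | intermediate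
8 | (3E)-1-[(1R,2R,4S)-1-bromo-2-hydroxy-4-(tert-butyldimethylsilyloxy)-2,6,6-trimethylcyclohexyl]-5-(tert-butyldimethylsilyloxy)-3-methylpent-3-en-2-one (5-OH anti, 6-Br syn to the 3-silyloxy group; in equilibrium with its cyclic hemiketal) | C[C@@]1(O)C[C@@H](O[Si](C)(C)C(C)(C)C)CC(C)(C)[C@]1(Br)CC(=O)/C(C)=C/CO[Si](C)(C)C(C)(C)C | intermediate
9 | (3E)-5-(tert-butyldimethylsilyloxy)-1-[(1S,4S,6R)-4-(tert-butyldimethylsilyloxy)-2,2,6-trimethyl-7-oxabicyclo[4.1.0]heptan-1-yl]-3-methylpent-3-en-2-one | CC(C)(C)[Si](C)(C)OC/C=C(\C)C(=O)C[C@@]12O[C@]1(C)C[C@@H](O[Si](C)(C)C(C)(C)C)CC2(C)C | intermediate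
10 | (3E)-5-hydroxy-1-[(1S,4S,6R)-4-hydroxy-2,2,6-trimethyl-7-oxabicyclo[4.1.0]heptan-1-yl]-3-methylpent-3-en-2-one | OC/C=C(\C)C(=O)C[C@@]12O[C@]1(C)C[C@@H](O)CC2(C)C | intermediate
11 | (3E)-5-bromo-1-[(1S,4S,6R)-4-hydroxy-2,2,6-trimethyl-7-oxabicyclo[4.1.0]heptan-1-yl]-3-methylpent-3-en-2-one | BrC/C=C(\C)C(=O)C[C@@]12O[C@]1(C)C[C@@H](O)CC2(C)C | intermediate
12 | (2E,4E,6E)-2,7-dimethylocta-2,4,6-trienedial | O=C/C(C)=C/C=C/C=C(C)/C=O | starting material
13 | [(2E)-5-[(1S,4S,6R)-4-hydroxy-2,2,6-trimethyl-7-oxabicyclo[4.1.0]heptan-1-yl]-3-methyl-4-oxopent-2-en-1-yl]triphenylphosphonium bromide | [Br-].O=C(C[C@@]12O[C@]1(C)C[C@@H](O)CC2(C)C)/C(C)=C/C[P+](c1ccccc1)(c1ccccc1)c1ccccc1 | intermediate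
14 | (3E)-1-[(1S,4S,6R)-4-hydroxy-2,2,6-trimethyl-7-oxabicyclo[4.1.0]heptan-1-yl]-3-methyl-5-(triphenyl-λ5-phosphanylidene)pent-3-en-2-one | O=C(C[C@@]12O[C@]1(C)C[C@@H](O)CC2(C)C)/C(C)=C/C=P(c1ccccc1)(c1ccccc1)c1ccccc1 | intermediate
15 | (2E,4E,6E,8E,10E)-13-[(1S,4S,6R)-4-hydroxy-2,2,6-trimethyl-7-oxabicyclo[4.1.0]heptan-1-yl]-2,7,11-trimethyl-12-oxotrideca-2,4,6,8,10-pentaenal, (3S,5R,6S) in carotenoid numbering | C\C(C=O)=C/C=C/C=C(C)/C=C/C=C(\C)C(=O)C[C@@]12O[C@]1(C)C[C@@H](O)CC2(C)C | target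

**Totals**
Total step count: 7. Longest linear sequence: 7 steps (1 → 2 → 5 → 7 → 9 → 10 → 11 → 15).

**Steps most likely to fail, with fallbacks**

Step 3 (rearrangement and alkene equilibration). The hindered tertiary carbinol may esterify slowly on vanadium or dehydrate, and the equilibration relies on the ring-tetrasubstituted isomer being the thermodynamic sink. The fallback sets out from 5 and keeps the sigmatropic oxygen shift but runs it on an ester. Deprotonation (n-BuLi) and acylation with Ac2O give the propargylic acetate F1. AgBF4 (5 mol %) in CH2Cl2 effects the [3,3]-acyloxy shift to the allenyl acetate F2. K2CO3 in MeOH cleaves the enol ester and the released dienolate equilibrates to 7, where the route is rejoined.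

Step 4 (bromohydrin and closure). The β-bromo ketone 8 could lose HBr (E1cB) or be trapped as cyclic ketals instead of closing, and the facial argument is by analogy, not measured on this substrate. The fallback sets out from 7 and takes the carbonyl out of play. Luche reduction (NaBH4, CeCl3·7H2O, MeOH) gives the allylic alcohol F3 and acetylation (Ac2O, pyridine) the acetate F4. NBS in aqueous THF gives the bromohydrin acetate F5 by the same facial course. K2CO3 in MeOH closes the epoxide and removes the acetate to give the epoxy alcohol F6. Buffered Dess–Martin oxidation returns the ketone and rejoins the route at 9.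

Step 7 (Wittig olefination). The stabilised ylide may react sluggishly, over-olefinate the dialdehyde or give an E/Z mixture that resists equilibration. The fallback sets out from 11. An Arbuzov reaction with P(OEt)3 (80 °C) gives the allylic phosphonate F7. A Masamune–Roush Horner–Wadsworth–Emmons reaction (LiCl, i-Pr2NEt, MeCN, rt) with 12 then gives 15 directly with high E selectivity.

**Further compounds**
F1 | step 3 | (4R,6R)-4-(tert-butyldimethylsilyloxy)-1-[(3E)-5-(tert-butyldimethylsilyloxy)-3-methylpent-3-en-1-yn-1-yl]-2,2,6-trimethylcyclohexyl acetate | C[C@@H]1C[C@@H](O[Si](C)(C)C(C)(C)C)CC(C)(C)C1(OC(C)=O)C#C/C(C)=C/CO[Si](C)(C)C(C)(C)C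
F2 | step 3 | (3E)-5-(tert-butyldimethylsilyloxy)-1-[(4R,6R)-4-(tert-butyldimethylsilyloxy)-2,2,6-trimethylcyclohexylidene]-3-methylpenta-1,3-dien-2-yl acetate (allenyl acetate) | C[C@@H]1C[C@@H](O[Si](C)(C)C(C)(C)C)CC(C)(C)C1=C=C(OC(C)=O)/C(C)=C/CO[Si](C)(C)C(C)(C)C
F3 | step 4 | (3E)-5-(tert-butyldimethylsilyloxy)-1-[(4R)-4-(tert-butyldimethylsilyloxy)-2,6,6-trimethylcyclohex-1-en-1-yl]-3-methylpent-3-en-2-ol (carbinol epimers) | CC1=C(CC(O)/C(C)=C/CO[Si](C)(C)C(C)(C)C)C(C)(C)C[C@H](O[Si](C)(C)C(C)(C)C)C1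
F4 | step 4 | (3E)-5-(tert-butyldimethylsilyloxy)-1-[(4R)-4-(tert-butyldimethylsilyloxy)-2,6,6-trimethylcyclohex-1-en-1-yl]-3-methylpent-3-en-2-yl acetate | CC1=C(CC(OC(C)=O)/C(C)=C/CO[Si](C)(C)C(C)(C)C)C(C)(C)C[C@H](O[Si](C)(C)C(C)(C)C)C1
F5 | step 4 | (3E)-1-[(1R,2R,4S)-1-bromo-2-hydroxy-4-(tert-butyldimethylsilyloxy)-2,6,6-trimethylcyclohexyl]-5-(tert-butyldimethylsilyloxy)-3-methylpent-3-en-2-yl acetate | C[C@@]1(O)C[C@@H](O[Si](C)(C)C(C)(C)C)CC(C)(C)[C@]1(Br)CC(OC(C)=O)/C(C)=C/CO[Si](C)(C)C(C)(C)C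
F6 | step 4 | (3E)-5-(tert-butyldimethylsilyloxy)-1-[(1S,4S,6R)-4-(tert-butyldimethylsilyloxy)-2,2,6-trimethyl-7-oxabicyclo[4.1.0]heptan-1-yl]-3-methylpent-3-en-2-ol | CC(C)(C)[Si](C)(C)OC/C=C(\C)C(O)C[C@@]12O[C@]1(C)C[C@@H](O[Si](C)(C)C(C)(C)C)CC2(C)C
F7 | step 7 | diethyl [(2E)-5-[(1S,4S,6R)-4-hydroxy-2,2,6-trimethyl-7-oxabicyclo[4.1.0]heptan-1-yl]-3-methyl-4-oxopent-2-en-1-yl]phosphonate | CCOP(=O)(OCC)C/C=C(\C)C(=O)C[C@@]12O[C@]1(C)C[C@@H](O)CC2(C)C
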